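**Question.** What stands in the ochre flask at 40 h, and which move adds most target?

in all of them: gas 5.4 mM (held)

|  | substrate | temperature | remark | time |
|---|---|---|---|---|
| ochre | 20 mM | 25 °C | the very flask that is asked about, followed so far |  |
| teal | 10 mM | 31 °C | run made earlier |  |
| flask | 20 mM | 25 °C |  | 40 h |

| run | time / h | target / % | substrate / % |
|---|---|---|---|
| ochre | 4.00 | 6.6 | 93.9 |
| ochre | 8.00 | 12.2 | 86.8 |
| ochre | 12.0 | 17.0 | 81.4 |
| ochre | 15.0 | 19.8 | 77.7 |
| ochre | 20.0 | 22.7 | 72.8 |
| ochre | 25.0 | 24.7 | 65.9 |
| teal | 1.33 | 2.8 | 96.9 |
| teal | 2.00 | 4.3 | 95.9 |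
| teal | 4.00 | 10.8 | 89.8 |
| teal | 6.00 | 16.1 | 82.8 |
| teal | 10.0 | 23.9 | 73.7 |
| teal | 15.0 | 31.6 | 64.2 |

(each reading ± 0.5 percentage points)

- noon: at 40 h take out 90 % of the target then present, then wait 20 h
- midnight: change nothing and wait 20 h more
- spring: at 40 h raise the temperature by 20 K, then wait 20 h
- dusk: at 40 h add substrate, 50.0 % of the amount charged, then wait 20 h

- for by-product the crystals are counted in
- as a solid, counted per litre of solution: crystals
- at the start none of reagent is dissolved
- target that was removed still counts
- on the list of suspects stand: substrate + reagent <-> target + by-product; gas <-> reagent; crystals <-> by-product; target + by-product -> side product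
- additions bring no volume worth counting

* target, in percent of the substrate first charged, at 40 h
* which option adds most target ("none" when 2 percentage points or less is all one gets) (noon / midnight / spring / dusk / none)
* target present, with what was taken out counted in, in percent of the substrate first charged, after noon
* target present, with what was taken out counted in, in percent of the substrate first charged, after dusk

**Two rates.** A substrate molecule that has become target stands at a fork: it stays, or it meets a by-product and leaves as side product. In fractions of the charge, supply is k·a, with a the substrate left. Loss is q·p·w, with p target and w by-product. Substrate in the ochre run reads k = 0.0167 h⁻¹. From 15.0 h to 25.0 h substrate fell 12 percentage points but target rose 4.9 points. That gap, taken per hour and over the square of target at 20.0 h, reads q = 0.134 h⁻¹.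

**Balance level.** Target and by-product are born together and leave together, so w equals p while no crystals form. Reckoned substrate at 40 h is 51.3 %, which gives 25.3 %. This is the balance level, the square root of k·a/q, where supply equals loss: a quasi-steady state.

**Moves.** Midnight follows the level down as substrate falls. By this reckoning, noon takes out 22.8 % of target but no by-product, so w stays that far above p for as long as no crystals form. Assuming none form, the same balance, 20 h later, gives 35.6 % in total. Dusk raises a and gives 30.1 %. Of these two, this reckoning puts noon ahead.

**Forecast, flask.** The forecast also names noon (“Noon narrowly beats dusk”), with 28 %, 36 % and 34 %, which is higher than this reckoning for now and for dusk. The flask gives 26.1 %, 34.8 % and 31.1 %, and noon is best.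

    substrate + reagent ⇌ target + by-product (K = 2.70, k = 9.50 × 10⁻⁴ M⁻¹ s⁻¹, Ea = 75.0 kJ mol⁻¹, ΔH = −11.0 kJ mol⁻¹)
    gas ⇌ reagent, rate k2*(csat - [reagent]) (kL = 5.00 × 10⁻⁴ s⁻¹)
    crystals ⇌ by-product, rate k3*(cs3 - [by-product]) while solid is left; crystals form when [by-product] > cs3 (solubility = 6.30 mM, k = 2.20 × 10⁻⁴ s⁻¹)
    target + by-product → side product (k = 0.00170 M⁻¹ s⁻¹, Ea = 47.0 kJ mol⁻¹)
    (constants at 25 °C)

**Balance check.** At 40.0 h the ochre flask makes target at 0.942 of the rate at which it uses target up, so target is already falling, and its simulated substrate of 52.6 % puts the balance level at 25.6 %. Read at 72.0 h, the same flask holds 33.0 % substrate, which puts the level at 20.3 %, and its target stands at 22.3 %.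

(Readings and results were computed on assumed constants; scatter was added.)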